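**Plan**
1. Retrosynthesis: the C5–C6 and C7–C8 bonds are cut together (radical bicyclisation). Then come the C8–O ether bond of the remaining oxocane (carbenoid O–H insertion), C8–C17 (allylic alkylation), C1–C2 (aldol) and C10–C9 (conjugate addition to a chiral cyclohexenone).
2. Enabling feature: C8 is a fully substituted carbon bearing the ring-ether oxygen. In an oxocane (O, C4, C3, C2, C1, C10, C9, C8) the lactone ester C19(=O)–O–C7H=C6HCl hangs on C8 through C17, and an ethynyl group (C5≡C16) on C4 lies across the ether oxygen. A C8 radical therefore reaches C7 by 5-exo, and the resulting C6 radical reaches C5 by 6-exo.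
3. Forward order: cyclohexane → C2–C5 chain → oxocane → C17/C19 arm → one operation closes the γ-lactone, the oxane and with it the ten-membered carbocycle → desilylation.
4. Stereochemistry: the enone silyloxy centre (later erased at C11) relays to C10 and C1. D-Proline aldol sets C3/C4, chelation sets C2, directed reduction C14, the Ir catalyst C17, ring-face hydride delivery C9, equatorial ylide attack C11.
5. The cascade sets C6, C7 and C8 and is stereoconvergent: both C8 epimers and both enol-ester geometries collapse into one radical manifold.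

Key step: step 26

Remark (locants): briarane numbering is used. C1 quaternary (C15 methyl), C2/C3 CHOAc, C4 ether CH, C5(=C16H2), C6 CHCl, C7 lactone O–CH, C8 ether/lactone carbon, C9 CHOH, C10 ring-fusion CH, C11 C(OH)(C20H2OAc), C14 CHOAc, C17(C18H3)–C19(=O) lactone arm.
Remark (assumption): (R)-4-(tert-butyldimethylsilyloxy)cyclohex-2-enone, (4-methoxybenzyloxy)acetaldehyde and 3-(trimethylsilyl)propynal are taken as purchasable. Anhydrous chloroacetaldehyde is liberated from its commercial aqueous solution.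
Remark (mixtures): from the oxocane onward C8 is carried as an epimer mixture (no descriptor written), and the chlorovinyl ester as an E/Z mixture. Both elements vanish in the key step.

**Route**

Step 1
Reactants: 1 (4-methoxybenzyloxy)acetaldehyde; 2 3-(trimethylsilyl)propynal
Product: 3 (2R,3R)-3-hydroxy-2-[(4-methoxybenzyl)oxy]-5-(trimethylsilyl)pent-4-ynal
Conditions: D-proline (20 mol%), DMF, 4 °C, slow addition of 1 to 2 (2 equiv)
Reagents that add atoms: none
Why: Proline-catalysed direct cross-aldol (enamine of the α-alkoxy aldehyde, non-enolisable ynal as acceptor) should give the anti adduct through the hydrogen-bonded chair transition state, D-proline setting C3 and C4 as (R,R).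

Step 2
Reactants: 3 (2R,3R)-3-hydroxy-2-[(4-methoxybenzyl)oxy]-5-(trimethylsilyl)pent-4-ynal
Product: 4 (2R,3R)-2-[(4-methoxybenzyl)oxy]-3-(triethylsilyloxy)-5-(trimethylsilyl)pent-4-ynal
Conditions: TESOTf, 2,6-lutidine, CH2Cl2, −78 °C
Reagents that add atoms: triethylsilyl trifluoromethanesulfonate, CC[Si](CC)(CC)OS(=O)(=O)C(F)(F)F
Why: Silyl triflate protection of the propargylic alcohol blocks retro-aldol and keeps the C4 oxygen distinguishable from the C3 PMB ether.

Step 3
Reactants: 4 (2R,3R)-2-[(4-methoxybenzyl)oxy]-3-(triethylsilyloxy)-5-(trimethylsilyl)pent-4-ynal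
Product: 5 (2R,3R)-2-[(4-methoxybenzyl)oxy]-3-(triethylsilyloxy)pent-4-ynal
Conditions: AgNO3 (10 mol%), acetone/H2O/CH2Cl2, rt
Reagents that add atoms: none
Why: Silver(I)-catalysed protiodesilylation of the alkynyl–silicon bond runs under neutral conditions that should spare the TES ether and the epimerisable α-alkoxy aldehyde.

Step 4
Reactants: 6 (R)-4-(tert-butyldimethylsilyloxy)cyclohex-2-en-1-one
Product: 7 (R)-4-(tert-butyldimethylsilyloxy)-2-iodocyclohex-2-en-1-one
Conditions: I2, pyridine/CH2Cl2 (1:1), rt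
Reagents that add atoms: iodine, II
Why: α-Iodination of the enone by pyridine-mediated conjugate addition–elimination leaves the silyloxy stereocentre untouched.

Step 5
Reactants: 7 (R)-4-(tert-butyldimethylsilyloxy)-2-iodocyclohex-2-en-1-one
Product: 8 (R)-4-(tert-butyldimethylsilyloxy)-2-methylcyclohex-2-en-1-one
Conditions: Me4Sn, Pd2(dba)3 (2.5 mol%), AsPh3, CuI, NMP, 40 °C
Reagents that add atoms: tetramethylstannane, C[Sn](C)(C)C
Why: Stille coupling of the α-iodoenone is base-free and so avoids elimination of the γ-silyloxy group and aromatisation.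

Step 6
Reactants: 8 (R)-4-(tert-butyldimethylsilyloxy)-2-methylcyclohex-2-en-1-one
Product: 9 (3R,4R)-4-(tert-butyldimethylsilyloxy)-2-methyl-1-(trimethylsilyloxy)-3-vinylcyclohex-1-ene
Conditions: CH2=CHMgBr (1.5 equiv), CuBr·SMe2 (10 mol%), TMSCl, HMPA, THF, −78 °C; Et3N quench
Reagents that add atoms: vinylmagnesium bromide, C=C[Mg]Br; chlorotrimethylsilane, C[Si](C)(C)Cl
Why: Copper-catalysed conjugate addition with silyl trapping should deliver the vinyl group anti to the neighbouring silyloxy group (setting C10) and capture the enolate regiospecifically as the tetrasubstituted silyl enol ether.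

Step 7
Reactants: 9 (3R,4R)-4-(tert-butyldimethylsilyloxy)-2-methyl-1-(trimethylsilyloxy)-3-vinylcyclohex-1-ene; 5 (2R,3R)-2-[(4-methoxybenzyl)oxy]-3-(triethylsilyloxy)pent-4-ynal
Product: 10 aldol adduct (C14 ketone; quaternary C1; C2-OH; C3-OPMB; C4-OTES; C5≡C16H; C10-vinyl; C11-OTBS)
Conditions: MgBr2·OEt2 (3 equiv), CH2Cl2, −78 → −20 °C; pH 7 buffer
Reagents that add atoms: none
Why: Chelation-controlled Mukaiyama aldol: magnesium bridges the aldehyde and α-OPMB oxygens so attack should give the 2,3-syn carbinol (C2), and the aldehyde should enter the enol ether anti to the C10 vinyl group, fixing the quaternary C1.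

Step 8
Reactants: 10 aldol adduct
Product: 11 C2/C14 anti-diol (axial C14-OH)
Conditions: Me4NBH(OAc)3, MeCN/AcOH (1:1), −30 °C
Reagents that add atoms: none
Why: Evans–Saksena reduction delivers hydride intramolecularly from the C2-alkoxyborohydride to the β-hydroxy ketone and should give the 1,3-anti diol, which is the axial C14 alcohol.

Step 9
Reactants: 11 C2/C14 anti-diol
Product: 12 C2/C3/C14 triol (C4-OTES; C11-OTBS)
Conditions: DDQ, CH2Cl2/pH 7 buffer (10:1), 0 °C
Reagents that add atoms: none
Why: Oxidative PMB ether cleavage with DDQ in wet solvent should leave silyl ethers, alkyne and vinyl group untouched.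

Step 10
Reactants: 12 C2/C3/C14 triol
Product: 13 C2/C3/C14 triacetate
Conditions: Ac2O, pyridine, DMAP (cat.), CH2Cl2, rt
Reagents that add atoms: acetic anhydride, CC(=O)OC(C)=O
Why: DMAP-catalysed acetylation installs three of the target's acetates at a stage where only these hydroxyls are free.

Step 11
Reactants: 13 C2/C3/C14 triacetate
Product: 14 C9 aldehyde
Conditions: OsO4 (2 mol%), NaIO4, 2,6-lutidine, dioxane/H2O (3:1), rt
Reagents that add atoms: sodium periodate (oxygen of the new C=O, relayed by OsO4), [Na+].[O-]I(=O)(=O)=O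
Why: Lemieux–Johnson cleavage of the only alkene unmasks the C9 aldehyde while the terminal alkyne is inert to osmylation.

Step 12
Reactants: 14 C9 aldehyde
Product: 16 C9-keto C8-diazo tert-butyl ester, via diazo aldol adduct 15 (not isolated)
Conditions: N2CHCO2t-Bu, DBU (20 mol%), MeCN, 0 °C → rt; then IBX, DMSO, rt
Reagents that add atoms: tert-butyl diazoacetate, CC(C)(C)OC(=O)C=[N+]=[N-]
Why: Base-catalysed aldol-type addition of the diazoacetate then IBX oxidation of the diazo carbinol gives the acceptor/acceptor diazo compound; C10 is the all-equatorial epimer, so transient enolisation should be harmless.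

Step 13
Reactants: 16 C9-keto C8-diazo tert-butyl ester
Product: 17 C4 alcohol of the diazo keto ester
Conditions: HF·pyridine, pyridine, THF, 0 °C
Reagents that add atoms: none
Why: Selective desilylation: a secondary TES ether is cleaved much faster than the TBS ether, and pyridine buffering should suppress C3→C4 acetyl migration.

Step 14
Reactants: 17 C4 alcohol of the diazo keto ester
Product: 18 oxocan-3-one (ring O–C4–C3–C2–C1–C10–C9–C8; C8-H with CO2t-Bu; C9 ketone)
Conditions: Rh2(OAc)4 (2 mol%), CH2Cl2, reflux, syringe-pump addition (final 2 mM)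
Reagents that add atoms: none
Why: Intramolecular rhodium-carbenoid O–H insertion of a diazo β-keto ester, a known route to medium-ring ethers, should close the eight-membered ring and leaves the C4 stereocentre untouched.

Step 15
Reactants: 18 oxocan-3-one
Product: 19 C8-(but-3-en-2-yl) quaternary β-keto ester (C17 stereocentre set)
Conditions: [Ir(cod)Cl]2 (2 mol%), BINOL-derived bis(1-phenylethyl)amine phosphoramidite (4 mol%), TBD (10 mol%), (E)-crotyl methyl carbonate, THF, 35 °C
Reagents that add atoms: (E)-but-2-en-1-yl methyl carbonate, C/C=C/COC(=O)OC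
Why: Iridium-catalysed branched-selective allylic alkylation forms C8–C17 at the substituted allyl terminus; the ligand enantiomer is chosen so the catalyst sets C17, while the C8 configuration does not matter.

Step 16
Reactants: 19 C8-(but-3-en-2-yl) quaternary β-keto ester
Product: 20 (9S)-alcohol
Conditions: NaBH4, THF/MeOH (4:1), −20 → 0 °C
Reagents that add atoms: none
Why: Borohydride reduction of the ring ketone; hydride should approach from the face opposite the axial C15 methyl of the trans-fused cyclohexane, giving the 9S carbinol.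

Step 17
Reactants: 20 (9S)-alcohol
Product: 21 C9 TBS ether
Conditions: TBSOTf, 2,6-lutidine, CH2Cl2, 0 °C → rt
Reagents that add atoms: tert-butyldimethylsilyl trifluoromethanesulfonate, CC(C)(C)[Si](C)(C)OS(=O)(=O)C(F)(F)F
Why: Silyl triflate protection of the hindered C9 hydroxyl is needed because a free C9–OH would lactonise onto the C19 carboxyl derivatives made later.

Step 18
Reactants: 21 C9 TBS ether
Product: 22 C11 alcohol (C9-OTBS retained)
Conditions: HF·pyridine, pyridine, THF, 0 °C → rt
Reagents that add atoms: none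
Why: Sterically differentiated desilylation: the ordinary cyclohexyl C11 TBS ether should cleave far faster than the C9 TBS ether flanked by the quaternary C8.

Step 19
Reactants: 22 C11 alcohol
Product: 23 C11 ketone
Conditions: Dess–Martin periodinane, NaHCO3, CH2Cl2, rt
Reagents that add atoms: none
Why: Buffered Dess–Martin oxidation of the only free secondary alcohol erases the relay stereocentre and provides the ketone for C20 introduction.

Step 20
Reactants: 23 C11 ketone
Product: 24 C11/C20 spiro-epoxide (axial C11–O)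
Conditions: Me3S(O)I, NaH, DMSO/THF, rt
Reagents that add atoms: trimethylsulfoxonium iodide, C[S+](C)(C)=O.[I-]
Why: Corey–Chaykovsky epoxidation: axial approach is blocked by the syn-axial C15 methyl, so the sulfoxonium ylide should deliver the methylene equatorially and leave the C11 oxygen axial as in the target.

Step 21
Reactants: 24 C11/C20 spiro-epoxide
Product: 25 C11 tertiary alcohol with C20 acetate (all four acetates in place)
Conditions: CsOAc, AcOH, DMF, 70 °C
Reagents that add atoms: acetic acid (delivered as caesium acetate, CC(=O)[O-].[Cs+]), CC(=O)O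
Why: SN2 opening of the epoxide at the primary carbon C20 by acetate gives the C20 acetate and the free tertiary C11 alcohol with retention at C11.

Step 22
Reactants: 25 C11 tertiary alcohol with C20 acetate
Product: 27 C19 carboxylic acid, via C19 aldehyde 26 (not isolated)
Conditions: OsO4 (2 mol%), NaIO4, 2,6-lutidine, dioxane/H2O; then NaClO2, NaH2PO4, 2-methyl-2-butene, t-BuOH/H2O, 0 °C
Reagents that add atoms: sodium periodate, [Na+].[O-]I(=O)(=O)=O; sodium chlorite, [Na+].[O-]Cl=O
Why: Lemieux–Johnson cleavage of the butenyl alkene followed directly by Pinnick oxidation turns the vinyl group into the C19 acid under conditions that should not epimerise C17.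

Step 23
Reactants: 27 C19 carboxylic acid
Product: 30 2-chlorovinyl ester (E/Z mixture), via acid chloride 28 (not isolated), via 1,2-dichloroethyl ester 29 (not isolated)
Conditions: 1-chloro-N,N,2-trimethylpropenylamine, CH2Cl2, 0 °C; ClCH2CHO (anhydrous), ZnCl2 (10 mol%), −20 → 0 °C; then Et3N, 0 °C → rt
Reagents that add atoms: chloroacetaldehyde, ClCC=O
Why: Neutral acyl chloride formation, Lewis-acid-catalysed addition of the acyl chloride across the aldehyde C=O to the α-chloroalkyl ester and base-induced loss of HCl (acylal chloride as leaving group) give the enol ester; no amine is present while the acyl chloride exists, so C17 should not scramble through a ketene.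

Step 24
Reactants: 30 2-chlorovinyl ester
Product: 31 C8 carboxylic acid
Conditions: TFA/CH2Cl2 (1:4), 0 °C
Reagents that add atoms: none
Why: Acidolysis of the tert-butyl ester (E1 loss of isobutene) should spare the acetates, the hindered silyl ether and the electron-poor enol ester.

Step 25
Reactants: 31 C8 carboxylic acid
Product: 32 C8 N-acyloxyphthalimide (redox-active ester)
Conditions: N-hydroxyphthalimide, DIC, CH2Cl2, 0 °C → rt (no DMAP)
Reagents that add atoms: N-hydroxyphthalimide, O=C1c2ccccc2C(=O)N1O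
Why: Carbodiimide esterification gives the redox-active ester; amine bases are left out so that the C8 carboxylate does not attack the neighbouring enol ester to form a succinic anhydride.

Step 26
Reactants: 32 C8 N-acyloxyphthalimide
Product: 33 9-O-TBS ether of the target (γ-lactone, oxane and ten-membered ring closed)
Conditions: Ru(bpy)3(PF6)2 (2 mol%), Hantzsch ester (1.5 equiv), i-Pr2NEt·HBF4 (1 equiv), CH2Cl2 (5 mM), blue LEDs, 25 °C
Reagents that add atoms: none
Why: Reductive quenching of photoexcited Ru(II) by the Hantzsch ester gives Ru(I), which transfers an electron to the N-acyloxyphthalimide; loss of phthalimide anion and CO2 turns either C8 epimer of 32 into the same tertiary α-alkoxy C8 radical, which adds 5-exo-trig to C7 of the 2-chlorovinyl ester (γ-lactone, C7–C8), the α-chloro C6 radical so formed adds 6-exo-dig to C5 of the ethynyl group (oxane ring, C5–C6, which also completes the ten-membered carbocycle), and the C16 vinyl radical takes hydrogen from the Hantzsch ester. The closest known reaction types are decarboxylative radical generation from redox-active esters of tertiary α-oxy acids, ester-tethered 5-exo radical lactonisation as in atom-transfer cyclisation of unsaturated haloesters, and tandem 5-exo/6-exo-dig enyne radical cyclisation. C8 and C7: the planar C8 radical should close so that the C18 methyl on C17 (fixed in step 15) and the C6 arm on C7 both avoid the bulky C9(OTBS)–C10 branch and lie syn to the ring oxygen, which is the cis-fused oxabicycle; only this isomer can continue, because the alkyne on C4 is then within reach across the ether oxygen. C6: in the chair-like 6-exo transition state chlorine should sit equatorial, because the axial position is 1,3-diaxial to the C3 and C9 arms of the oxocane bridge. The step needs cyclisation to outrun hydrogen transfer to the C8 radical, which the fully substituted radical centre, the weak hydrogen donor at high dilution and the radical-stabilising chlorine on the acceptor should secure, and it needs no control of C8 or alkene geometry in 32 because both are erased in the radical.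

Step 27
Reactants: 33 9-O-TBS ether of the target
Product: 34 CNP0190959.1 (target)
Conditions: HF·pyridine, THF, 0 → 40 °C
Reagents that add atoms: none
Why: Acidic fluoride desilylation frees the C9 hydroxyl under non-basic conditions that should be compatible with the four acetates, the allylic chloride and the lactone.

**Compound list**
1 | (4-methoxybenzyloxy)acetaldehyde | O=CCOCc1ccc(OC)cc1 | starting material
2 | 3-(trimethylsilyl)propynal | O=CC#C[Si](C)(C)C | starting material
3 | (2R,3R)-3-hydroxy-2-[(4-methoxybenzyl)oxy]-5-(trimethylsilyl)pent-4-ynal | O=C[C@H](OCc1ccc(OC)cc1)[C@H](O)C#C[Si](C)(C)C | intermediate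
4 | (2R,3R)-2-[(4-methoxybenzyl)oxy]-3-(triethylsilyloxy)-5-(trimethylsilyl)pent-4-ynal | O=C[C@H](OCc1ccc(OC)cc1)[C@H](O[Si](CC)(CC)CC)C#C[Si](C)(C)C | intermediate
5 | (2R,3R)-2-[(4-methoxybenzyl)oxy]-3-(triethylsilyloxy)pent-4-ynal | O=C[C@H](OCc1ccc(OC)cc1)[C@H](O[Si](CC)(CC)CC)C#C | intermediate
6 | (R)-4-(tert-butyldimethylsilyloxy)cyclohex-2-en-1-one | O=C1C=C[C@H](O[Si](C)(C)C(C)(C)C)CC1 | starting material
7 | (R)-4-(tert-butyldimethylsilyloxy)-2-iodocyclohex-2-en-1-one | O=C1C(I)=C[C@H](O[Si](C)(C)C(C)(C)C)CC1 | intermediate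
8 | (R)-4-(tert-butyldimethylsilyloxy)-2-methylcyclohex-2-en-1-one | O=C1C(C)=C[C@H](O[Si](C)(C)C(C)(C)C)CC1 | intermediate
9 | (3R,4R)-4-(tert-butyldimethylsilyloxy)-2-methyl-1-(trimethylsilyloxy)-3-vinylcyclohex-1-ene | C=C[C@H]1[C@H](O[Si](C)(C)C(C)(C)C)CCC(O[Si](C)(C)C)=C1C | intermediate
10 | aldol adduct: C14 ketone, quaternary C1, C2-OH, C3-OPMB, C4-OTES, terminal alkyne, C10-vinyl, C11-OTBS | C#C[C@@H](O[Si](CC)(CC)CC)[C@@H](OCc1ccc(OC)cc1)[C@H](O)[C@@]2(C)C(=O)CC[C@@H](O[Si](C)(C)C(C)(C)C)[C@@H]2C=C | intermediate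
11 | C2/C14 anti-diol of 10 (axial C14-OH) | C#C[C@@H](O[Si](CC)(CC)CC)[C@@H](OCc1ccc(OC)cc1)[C@H](O)[C@@]2(C)[C@@H](O)CC[C@@H](O[Si](C)(C)C(C)(C)C)[C@@H]2C=C | intermediate
12 | C2/C3/C14 triol | C#C[C@@H](O[Si](CC)(CC)CC)[C@@H](O)[C@H](O)[C@@]2(C)[C@@H](O)CC[C@@H](O[Si](C)(C)C(C)(C)C)[C@@H]2C=C | intermediate
13 | C2/C3/C14 triacetate | C#C[C@@H](O[Si](CC)(CC)CC)[C@@H](OC(C)=O)[C@H](OC(C)=O)[C@@]2(C)[C@@H](OC(C)=O)CC[C@@H](O[Si](C)(C)C(C)(C)C)[C@@H]2C=C | intermediate
14 | C9 aldehyde | C#C[C@@H](O[Si](CC)(CC)CC)[C@@H](OC(C)=O)[C@H](OC(C)=O)[C@@]2(C)[C@@H](OC(C)=O)CC[C@@H](O[Si](C)(C)C(C)(C)C)[C@@H]2C=O | intermediate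
15 | diazo aldol adduct (C9 carbinol, C8 diazo, tert-butyl ester; C9 epimers) | C#C[C@@H](O[Si](CC)(CC)CC)[C@@H](OC(C)=O)[C@H](OC(C)=O)[C@@]2(C)[C@@H](OC(C)=O)CC[C@@H](O[Si](C)(C)C(C)(C)C)[C@@H]2C(O)C(=[N+]=[N-])C(=O)OC(C)(C)C | intermediate
16 | C9-keto C8-diazo tert-butyl ester | C#C[C@@H](O[Si](CC)(CC)CC)[C@@H](OC(C)=O)[C@H](OC(C)=O)[C@@]2(C)[C@@H](OC(C)=O)CC[C@@H](O[Si](C)(C)C(C)(C)C)[C@@H]2C(=O)C(=[N+]=[N-])C(=O)OC(C)(C)C | intermediate
17 | C4 alcohol of 16 | C#C[C@@H](O)[C@@H](OC(C)=O)[C@H](OC(C)=O)[C@@]2(C)[C@@H](OC(C)=O)CC[C@@H](O[Si](C)(C)C(C)(C)C)[C@@H]2C(=O)C(=[N+]=[N-])C(=O)OC(C)(C)C | intermediate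
18 | oxocan-3-one fused to the cyclohexane: C8-H with CO2t-Bu (C8 epimers), C9 ketone, C4 ethynyl | C#C[C@H]1OC(C(=O)OC(C)(C)C)C(=O)[C@H]2[C@H](O[Si](C)(C)C(C)(C)C)CC[C@H](OC(C)=O)[C@]2(C)[C@@H](OC(C)=O)[C@@H]1OC(C)=O | intermediate
19 | C8-(but-3-en-2-yl) quaternary β-keto ester (C17 set; C8 epimers) | C#C[C@H]1OC(C(=O)OC(C)(C)C)([C@@H](C)C=C)C(=O)[C@H]2[C@H](O[Si](C)(C)C(C)(C)C)CC[C@H](OC(C)=O)[C@]2(C)[C@@H](OC(C)=O)[C@@H]1OC(C)=O | intermediate
20 | (9S)-alcohol | C#C[C@H]1OC(C(=O)OC(C)(C)C)([C@@H](C)C=C)[C@@H](O)[C@H]2[C@H](O[Si](C)(C)C(C)(C)C)CC[C@H](OC(C)=O)[C@]2(C)[C@@H](OC(C)=O)[C@@H]1OC(C)=O | intermediate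
21 | C9 TBS ether | C#C[C@H]1OC(C(=O)OC(C)(C)C)([C@@H](C)C=C)[C@@H](O[Si](C)(C)C(C)(C)C)[C@H]2[C@H](O[Si](C)(C)C(C)(C)C)CC[C@H](OC(C)=O)[C@]2(C)[C@@H](OC(C)=O)[C@@H]1OC(C)=O | intermediate
22 | C11 alcohol | C#C[C@H]1OC(C(=O)OC(C)(C)C)([C@@H](C)C=C)[C@@H](O[Si](C)(C)C(C)(C)C)[C@H]2[C@H](O)CC[C@H](OC(C)=O)[C@]2(C)[C@@H](OC(C)=O)[C@@H]1OC(C)=O | intermediate
23 | C11 ketone | C#C[C@H]1OC(C(=O)OC(C)(C)C)([C@@H](C)C=C)[C@@H](O[Si](C)(C)C(C)(C)C)[C@H]2C(=O)CC[C@H](OC(C)=O)[C@]2(C)[C@@H](OC(C)=O)[C@@H]1OC(C)=O | intermediate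
24 | C11/C20 spiro-epoxide | C#C[C@H]1OC(C(=O)OC(C)(C)C)([C@@H](C)C=C)[C@@H](O[Si](C)(C)C(C)(C)C)[C@H]2[C@]3(CO3)CC[C@H](OC(C)=O)[C@]2(C)[C@@H](OC(C)=O)[C@@H]1OC(C)=O | intermediate
25 | C11 tertiary alcohol, C20 acetate (tetraacetate) | C#C[C@H]1OC(C(=O)OC(C)(C)C)([C@@H](C)C=C)[C@@H](O[Si](C)(C)C(C)(C)C)[C@H]2[C@](O)(COC(C)=O)CC[C@H](OC(C)=O)[C@]2(C)[C@@H](OC(C)=O)[C@@H]1OC(C)=O | intermediate
26 | C19 aldehyde | C#C[C@H]1OC(C(=O)OC(C)(C)C)([C@@H](C)C=O)[C@@H](O[Si](C)(C)C(C)(C)C)[C@H]2[C@](O)(COC(C)=O)CC[C@H](OC(C)=O)[C@]2(C)[C@@H](OC(C)=O)[C@@H]1OC(C)=O | intermediate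
27 | C19 carboxylic acid | C#C[C@H]1OC(C(=O)OC(C)(C)C)([C@@H](C)C(=O)O)[C@@H](O[Si](C)(C)C(C)(C)C)[C@H]2[C@](O)(COC(C)=O)CC[C@H](OC(C)=O)[C@]2(C)[C@@H](OC(C)=O)[C@@H]1OC(C)=O | intermediate
28 | C19 acid chloride | C#C[C@H]1OC(C(=O)OC(C)(C)C)([C@@H](C)C(Cl)=O)[C@@H](O[Si](C)(C)C(C)(C)C)[C@H]2[C@](O)(COC(C)=O)CC[C@H](OC(C)=O)[C@]2(C)[C@@H](OC(C)=O)[C@@H]1OC(C)=O | intermediate
29 | 1,2-dichloroethyl ester at C19 | C#C[C@H]1OC(C(=O)OC(C)(C)C)([C@@H](C)C(=O)OC(Cl)CCl)[C@@H](O[Si](C)(C)C(C)(C)C)[C@H]2[C@](O)(COC(C)=O)CC[C@H](OC(C)=O)[C@]2(C)[C@@H](OC(C)=O)[C@@H]1OC(C)=O | intermediate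
30 | 2-chlorovinyl ester at C19 (E/Z), tert-butyl ester at C8 | C#C[C@H]1OC(C(=O)OC(C)(C)C)([C@@H](C)C(=O)OC=CCl)[C@@H](O[Si](C)(C)C(C)(C)C)[C@H]2[C@](O)(COC(C)=O)CC[C@H](OC(C)=O)[C@]2(C)[C@@H](OC(C)=O)[C@@H]1OC(C)=O | intermediate
31 | C8 carboxylic acid | C#C[C@H]1OC(C(=O)O)([C@@H](C)C(=O)OC=CCl)[C@@H](O[Si](C)(C)C(C)(C)C)[C@H]2[C@](O)(COC(C)=O)CC[C@H](OC(C)=O)[C@]2(C)[C@@H](OC(C)=O)[C@@H]1OC(C)=O | intermediate
32 | C8 N-acyloxyphthalimide (cascade precursor) | C#C[C@H]1OC(C(=O)ON3C(=O)c4ccccc4C3=O)([C@@H](C)C(=O)OC=CCl)[C@@H](O[Si](C)(C)C(C)(C)C)[C@H]2[C@](O)(COC(C)=O)CC[C@H](OC(C)=O)[C@]2(C)[C@@H](OC(C)=O)[C@@H]1OC(C)=O | intermediate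
33 | 9-O-TBS ether of the target | C=C1[C@H]2O[C@]3([C@@H](C)C(=O)O[C@H]3[C@H]1Cl)[C@@H](O[Si](C)(C)C(C)(C)C)[C@H]1[C@](O)(COC(C)=O)CC[C@H](OC(C)=O)[C@]1(C)[C@@H](OC(C)=O)[C@@H]2OC(C)=O | intermediate
34 | CNP0190959.1 | C=C1[C@H]2O[C@]3([C@@H](C)C(=O)O[C@H]3[C@H]1Cl)[C@@H](O)[C@H]1[C@](O)(COC(C)=O)CC[C@H](OC(C)=O)[C@]1(C)[C@@H](OC(C)=O)[C@@H]2OC(C)=O | target

**Count**
Total steps: 27. Longest linear sequence: 24 steps (steps 4–27, from 6); the aldehyde fragment 5 takes 3 steps (steps 1–3).

**Three steps most likely to fail**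

Step 26. The ester must reach its s-cis rotamer before the 5-exo closure, so hydrogen transfer to the C8 radical may win (simple hydrodecarboxylation). Alternatively the first closure may occur on the wrong face of C8, and the C6 radical is then quenched before it reaches the alkyne. The fallback sets out from 31 and comes back at 33. Acid 31 is converted through its acid chloride (1-chloro-N,N,2-trimethylpropenylamine, then potassium O-ethyl xanthate) into the S-acyl xanthate F1. Visible-light irradiation (or lauroyl peroxide, 1,2-dichloroethane, reflux) gives the acyl radical, which loses CO. With no hydrogen donor present the C8 radical can only return to a xanthate or cyclise, and the cyclised C6 radical is stored by group transfer as the α-chloro xanthate F2 (lactone closed, alkyne intact). In a separate operation Bu3SnH/AIBN (slow addition, benzene, 80 °C) regenerates the C6 radical, which closes 6-exo-dig and is reduced to 33.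

Step 14. The rhodium carbenoid may be diverted into 1,5 C–H insertion, ylide formation with neighbouring oxygens or dimerisation instead of closing the eight-membered ring. The fallback sets out from 14 and comes back at 18. Roskamp homologation of 14 (tert-butyl diazoacetate, SnCl2, CH2Cl2) gives the β-keto ester F3, and HF·pyridine frees the C4 alcohol F4. Iodine(III)-mediated oxidative α-alkoxylation (PhI(OAc)2 or PhIO/BF3·OEt2, high dilution) then lets the C4 hydroxyl displace the iodonium enolate at C8. This gives 18 by an umpolung etherification that does not touch the C4 stereocentre.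

Step 7. Conversion may be low, or retro-aldol may intervene at the congested quaternary centre, and chelation control may erode (Felkin-type attack giving the C2 epimer). The fallback sets out from 9 and comes back at 10. NBS converts 9 into the α-bromo ketone F5. SmI2 (THF, −78 °C, added to F5 in the presence of 5) generates the samarium(III) enolate regiospecifically, and it should add to 5 through a closed transition state in which samarium bridges the aldehyde and α-OPMB oxygens. This is a Reformatsky-type aldol that tolerates quaternary-centre formation.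

**Further compounds**
F1 | step 26 | S-acyl O-ethyl xanthate of acid 31 | C#C[C@H]1OC(C(=O)SC(=S)OCC)([C@@H](C)C(=O)OC=CCl)[C@@H](O[Si](C)(C)C(C)(C)C)[C@H]2[C@](O)(COC(C)=O)CC[C@H](OC(C)=O)[C@]2(C)[C@@H](OC(C)=O)[C@@H]1OC(C)=O
F2 | step 26 | monocyclised lactone with C6 chloro xanthate (C6 epimers), alkyne intact | C#C[C@H]2O[C@]3([C@@H](C)C(=O)O[C@H]3C(Cl)SC(=S)OCC)[C@@H](O[Si](C)(C)C(C)(C)C)[C@H]1[C@](O)(COC(C)=O)CC[C@H](OC(C)=O)[C@]1(C)[C@@H](OC(C)=O)[C@@H]2OC(C)=O
F3 | step 14 | tert-butyl β-keto ester (C9 ketone, C8 methylene, C4-OTES) | C#C[C@@H](O[Si](CC)(CC)CC)[C@@H](OC(C)=O)[C@H](OC(C)=O)[C@@]2(C)[C@@H](OC(C)=O)CC[C@@H](O[Si](C)(C)C(C)(C)C)[C@@H]2C(=O)CC(=O)OC(C)(C)C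
F4 | step 14 | C4 alcohol of F3 | C#C[C@@H](O)[C@@H](OC(C)=O)[C@H](OC(C)=O)[C@@]2(C)[C@@H](OC(C)=O)CC[C@@H](O[Si](C)(C)C(C)(C)C)[C@@H]2C(=O)CC(=O)OC(C)(C)C
F5 | step 7 | (3S,4R)-2-bromo-4-(tert-butyldimethylsilyloxy)-2-methyl-3-vinylcyclohexan-1-one (C2 epimers) | C=C[C@H]1[C@H](O[Si](C)(C)C(C)(C)C)CCC(=O)C1(C)Br
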